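**Retrosynthetic overview**
1. The target comes from its 7-O-methoxymethyl (MOM) flavone: C2 of ring C is set last by ligand-controlled CuH 1,4-reduction of the chromone C2=C3 bond, then the MOM group is removed.
2. Ring B is cut at C2'–C3' and C1'–C6' into a 2-ethynylchromone (rings A and C) and a pyran-fused 2-pyrone; [4+2] addition across pyrone C3/C6 and loss of CO2 rebuild it.
3. Feature used: C3' (pyran carbon), C4' (pyran oxygen) and C5' (prenyl) of ring B are three neighbouring carbons that map onto C3, C4 and C5 of a 4-hydroxy-5-prenyl-2-pyrone annulated with 3-methylbut-2-enal; C6' is pyrone C6, and C1' and C2' are the alkyne carbons.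
4. Pyrone arm: methyl acetoacetate, two γ-dianion reactions (prenylation, formylation), lactonisation, Knoevenagel/6π closure. Alkyne arm: 2,4-dihydroxyacetophenone, Claisen acylation with a silylpropiolate, cyclodehydration, MOM protection, desilylation.
5. Ring order: ring C onto ring A; 2-pyrone, then dimethylpyran; ring B last.

Key step: step 7

Remark: the sense of induction of the bisphosphine in step 8 is assigned by model only; the antipodal ligand is to be used if the first run shows the opposite sense.

**Step 1**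
Reactants: 1 methyl acetoacetate; 2 prenyl bromide (1-bromo-3-methylbut-2-ene)
Product: 3 methyl 7-methyl-3-oxooct-6-enoate
Conditions: NaH (1.1 equiv), THF, 0 °C; n-BuLi (1.05 equiv), 0 °C; 2, 0 °C to rt; aq. HCl
Reagents that add atoms: none
Why: Weiler dianion alkylation, in which the α,γ-dianion of the β-keto ester reacts at its more basic γ-carbon with the primary allylic bromide by SN2 substitution.

**Step 2**
Reactants: 3 methyl 7-methyl-3-oxooct-6-enoate
Product: 5 4-hydroxy-5-(3-methylbut-2-enyl)-2H-pyran-2-one, via methyl 4-formyl-7-methyl-3-oxooct-6-enoate 4 (not isolated)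
Conditions: LiN(iPr)2 (3.0 equiv), THF, −78 to 0 °C; HCO2Me (2 equiv), −78 to 0 °C; cold aq. HCl to pH 3; crude 4, DBU (1.5 equiv), toluene, 80 °C; cold dilute HCl
Reagents that add atoms: methyl formate, COC=O
Why: Claisen acylation of the α,γ-dianion at the γ-carbon by the formate (dianion acylation, the third equivalent of base taking the proton of the more acidic product) gives β-keto aldehyde 4, whose chelated enol oxygen closes onto the methyl ester under DBU (lactonisation to the 2-pyrone); base is chosen for the closure because acid would add the C4 hydroxyl to the prenyl alkene.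

**Step 3**
Reactants: 5 4-hydroxy-5-(3-methylbut-2-enyl)-2H-pyran-2-one; 6 3-methylbut-2-enal
Product: 8 2,2-dimethyl-8-(3-methylbut-2-enyl)-2H,5H-pyrano[4,3-b]pyran-5-one, via alkylidene pyran-2,4-dione 7 (not isolated)
Conditions: ethylenediammonium diacetate (10 mol %), toluene, 80 °C
Reagents that add atoms: none
Why: Knoevenagel condensation at pyrone C3 followed by 6π-oxa-electrocyclisation of the 1-oxatriene through the C4 oxygen (formal [3+3] annulation of a 4-hydroxy-2-pyrone with an enal), which keeps the 2-pyrone and ties up the C4 oxygen next to the prenyl group.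

**Step 4**
Reactants: 9 2,4-dihydroxyacetophenone; 10 ethyl 3-(trimethylsilyl)propiolate
Product: 12 7-hydroxy-2-[(trimethylsilyl)ethynyl]-4H-chromen-4-one, via 1-(2,4-dihydroxyphenyl)-5-(trimethylsilyl)pent-4-yne-1,3-dione 11 (not isolated)
Conditions: LiN(SiMe3)2 (4.2 equiv), THF, −78 to −10 °C; 10, −78 to 0 °C; aq. HCl; crude 11, AcOH, H2SO4 (cat.), 60 °C
Reagents that add atoms: none
Why: Crossed Claisen acylation of the lithium enolate (both phenols masked as lithium phenoxides) by the ynoate ester gives 1,3-diketone 11, and acid-catalysed attack of the 2-hydroxyl on the C3 carbonyl with dehydration (Baker–Venkataraman-type chromone closure) forms ring C, the silyl group shielding the alkyne terminus from conjugate addition.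

**Step 5**
Reactants: 12 7-hydroxy-2-[(trimethylsilyl)ethynyl]-4H-chromen-4-one
Product: 13 7-(methoxymethoxy)-2-[(trimethylsilyl)ethynyl]-4H-chromen-4-one
Conditions: MOMCl (1.3 equiv), K2CO3 (anhydrous, 2 equiv), acetone, 0 °C to rt
Reagents that add atoms: chloromethyl methyl ether, COCCl
Why: Williamson-type O-alkylation of the acidic 7-phenol, placed after ring C closure because the acid of step 4 would have cleaved a MOM ether.

**Step 6**
Reactants: 13 7-(methoxymethoxy)-2-[(trimethylsilyl)ethynyl]-4H-chromen-4-one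
Product: 14 2-ethynyl-7-(methoxymethoxy)-4H-chromen-4-one
Conditions: Bu4NF (1.1 equiv), AcOH (1.2 equiv), THF, −20 to 0 °C
Reagents that add atoms: none
Why: Fluoride-induced protodesilylation of the alkynylsilane, buffered with acetic acid so that no basic nucleophile adds to the ynenone or to chromone C2.

**Step 7**
Reactants: 8 2,2-dimethyl-8-(3-methylbut-2-enyl)-2H,5H-pyrano[4,3-b]pyran-5-one; 14 2-ethynyl-7-(methoxymethoxy)-4H-chromen-4-one
Product: 16 2-[2,2-dimethyl-8-(3-methylbut-2-enyl)-2H-chromen-6-yl]-7-(methoxymethoxy)-4H-chromen-4-one, via 2-oxabicyclo[2.2.2]octadienone lactone 15 (not isolated)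
Conditions: 8 (1.5 equiv), BHT (5 mol %), 1,2-dichlorobenzene, 170 °C, sealed tube, argon
Reagents that add atoms: none
Why: The 2-pyrone ring of 8 reacts as an electron-rich diene through C3 and C6 with the terminal alkyne of 14 in a concerted, asynchronous normal-demand Diels–Alder reaction, and bridged lactone 15 then loses CO2 in an irreversible retro-[4+2] step that gives the benzene ring directly; this is the known 2-pyrone–alkyne cycloaddition/decarboxylation route to arenes. Ring B is thus closed by intermolecular [4+2] cycloaddition, which forms C2'–C3' and C1'–C6', followed by extrusion of the O1–C2 bridge. No stereocenter results, since the two bridgehead centres of 15 become aromatic carbons. The step needs one orientation of the alkyne: pyrone C3 is the β-carbon of the C4 enol ether and the nucleophilic diene terminus, and the terminal alkyne carbon is the electrophilic end of the ynenone that runs through chromone C2=C3 to the C4 carbonyl, so these two carbons should join and the chromone should land para to the pyran oxygen. Sterics act in the same sense, because the fully substituted C3 meets the CH terminus and the unsubstituted C6 meets the substituted alkyne carbon. The pyrone diene is expected to react in preference to the 2H-pyran diene, which would have to bond at the carbon next to the gem-dimethyl group and at the tetrasubstituted ring-fusion carbon.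

**Step 8**
Reactants: 16 2-[2,2-dimethyl-8-(3-methylbut-2-enyl)-2H-chromen-6-yl]-7-(methoxymethoxy)-4H-chromen-4-one
Product: 18 (2S)-2-[2,2-dimethyl-8-(3-methylbut-2-enyl)-2H-chromen-6-yl]-7-(methoxymethoxy)-2,3-dihydro-4H-chromen-4-one, via silyl enol ether 17 (not isolated)
Conditions: Cu(OAc)2 (5 mol %), (S)-DTBM-SEGPHOS (5.5 mol %), (EtO)2MeSiH (3 equiv), toluene, 0 °C to rt; then aq. NH4Cl, THF, rt
Reagents that add atoms: none
Why: Ligand-controlled copper hydride 1,4-reduction of a 2-substituted chromone (asymmetric conjugate reduction), in which the bisphosphine–CuH complex delivers hydride to the Re face of C2 (O1 > C1' > C3) and so sets (2S), the copper enolate is trapped by the silane as silyl enol ether 17 so that neither β-elimination of the phenoxide nor 1,2-reduction follows, and mild hydrolysis gives the ketone, while the prenyl and chromene alkenes, which are not conjugated to an acceptor, stay untouched.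

**Step 9**
Reactants: 18 (2S)-2-[2,2-dimethyl-8-(3-methylbut-2-enyl)-2H-chromen-6-yl]-7-(methoxymethoxy)-2,3-dihydro-4H-chromen-4-one
Product: 19 (2S)-2-[2,2-dimethyl-8-(3-methylbut-2-enyl)-2H-chromen-6-yl]-7-hydroxy-2,3-dihydro-4H-chromen-4-one (the target)
Conditions: HCl (2 M in MeOH), rt to 40 °C
Reagents that add atoms: none
Why: Acid-catalysed acetal exchange of the MOM ether with methanol, under which C2 should keep its configuration because ring opening of a flavanone needs base, and the prenyl group has no free neighbouring hydroxyl to cyclise onto.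

**Compound list**
1 | methyl acetoacetate | COC(=O)CC(C)=O | starting material
2 | prenyl bromide (1-bromo-3-methylbut-2-ene) | CC(C)=CCBr | starting material
3 | methyl 7-methyl-3-oxooct-6-enoate | COC(=O)CC(=O)CCC=C(C)C | intermediate
4 | methyl 4-formyl-7-methyl-3-oxooct-6-enoate (racemic, enolised, not isolated) | COC(=O)CC(=O)C(C=O)CC=C(C)C | intermediate
5 | 4-hydroxy-5-(3-methylbut-2-enyl)-2H-pyran-2-one | O=C1C=C(O)C(CC=C(C)C)=CO1 | intermediate
6 | 3-methylbut-2-enal | CC(C)=CC=O | starting material
7 | 3-(3-methylbut-2-enylidene)-5-(3-methylbut-2-enyl)-2H-pyran-2,4(3H)-dione (not isolated) | CC(C)=CC=C1C(=O)OC=C(CC=C(C)C)C1=O | intermediate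
8 | 2,2-dimethyl-8-(3-methylbut-2-enyl)-2H,5H-pyrano[4,3-b]pyran-5-one | CC(C)=CCC1=COC(=O)C2=C1OC(C)(C)C=C2 | intermediate
9 | 2,4-dihydroxyacetophenone | CC(=O)c1ccc(O)cc1O | starting material
10 | ethyl 3-(trimethylsilyl)propiolate | CCOC(=O)C#C[Si](C)(C)C | starting material
11 | 1-(2,4-dihydroxyphenyl)-5-(trimethylsilyl)pent-4-yne-1,3-dione (not isolated) | O=C(CC(=O)C#C[Si](C)(C)C)c1ccc(O)cc1O | intermediate
12 | 7-hydroxy-2-[(trimethylsilyl)ethynyl]-4H-chromen-4-one | C[Si](C)(C)C#CC1=CC(=O)c2ccc(O)cc2O1 | intermediate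
13 | 7-(methoxymethoxy)-2-[(trimethylsilyl)ethynyl]-4H-chromen-4-one | C[Si](C)(C)C#CC1=CC(=O)c2ccc(OCOC)cc2O1 | intermediate
14 | 2-ethynyl-7-(methoxymethoxy)-4H-chromen-4-one | C#CC1=CC(=O)c2ccc(OCOC)cc2O1 | intermediate
15 | bridged lactone cycloadduct of 8 and 14, a 2-oxabicyclo[2.2.2]octa-5,7-dien-3-one with pyrone C3 bonded to the alkyne CH and pyrone C6 to the chromonyl-bearing alkyne carbon (racemic, not isolated) | O=C1OC2C(CC=C(C)C)=C3OC(C)(C)C=CC13C=C2C1=CC(=O)c2ccc(OCOC)cc2O1 | intermediate
16 | 2-[2,2-dimethyl-8-(3-methylbut-2-enyl)-2H-chromen-6-yl]-7-(methoxymethoxy)-4H-chromen-4-one | CC(C)=CCc1cc(C2=CC(=O)c3ccc(OCOC)cc3O2)cc2c1OC(C)(C)C=C2 | intermediate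
17 | (2S)-4-{[diethoxy(methyl)silyl]oxy}-2-[2,2-dimethyl-8-(3-methylbut-2-enyl)-2H-chromen-6-yl]-7-(methoxymethoxy)-2H-chromene (not isolated) | CC(C)=CCc1cc([C@@H]2C=C(O[Si](C)(OCC)OCC)c3ccc(OCOC)cc3O2)cc2c1OC(C)(C)C=C2 | intermediate
18 | (2S)-2-[2,2-dimethyl-8-(3-methylbut-2-enyl)-2H-chromen-6-yl]-7-(methoxymethoxy)-2,3-dihydro-4H-chromen-4-one | CC(C)=CCc1cc([C@@H]2CC(=O)c3ccc(OCOC)cc3O2)cc2c1OC(C)(C)C=C2 | intermediate
19 | (2S)-2-[2,2-dimethyl-8-(3-methylbut-2-enyl)-2H-chromen-6-yl]-7-hydroxy-2,3-dihydro-4H-chromen-4-one | CC(C)=CCc1cc([C@@H]2CC(=O)c3ccc(O)cc3O2)cc2c1OC(C)(C)C=C2 | target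

**Step count**
Total: 9 steps. Longest linear sequence: 6 steps (steps 1, 2, 3, 7, 8, 9, or equally steps 4, 5, 6, 7, 8, 9).

**Steps most likely to fail**

Step 7. Thermal electrocyclic opening of the 2H-pyran ring of 8 followed by hydrogen shift may consume the diene faster than the cycloaddition. The ynenone may also oligomerise at the temperature needed, or the alkyne may add in both orientations. The fallback builds ring B first as an aldehyde and closes ring C afterwards; it sets out from 9 and comes back to the route at 16. Compound 9 is protected selectively at the 4-hydroxyl (MOMCl, K2CO3, acetone; the 2-hydroxyl is hydrogen-bonded to the ketone) to give 1-[2-hydroxy-4-(methoxymethoxy)phenyl]ethanone F1. Commercial 3-bromo-4-hydroxybenzaldehyde is O-alkylated with 3-chloro-3-methylbut-1-yne (K2CO3, KI, CuI cat., acetone) to 3-bromo-4-[(2-methylbut-3-yn-2-yl)oxy]benzaldehyde F2. Heating F2 (N,N-diethylaniline, 190 °C) should give, by aryl propargyl ether Claisen rearrangement, hydrogen shift and 6π closure, 8-bromo-2,2-dimethyl-2H-chromene-6-carbaldehyde F3. Stille coupling with tributyl(3-methylbut-2-enyl)stannane (Pd(PPh3)4, DMF, 90 °C) then gives 2,2-dimethyl-8-(3-methylbut-2-enyl)-2H-chromene-6-carbaldehyde F4. Claisen–Schmidt condensation of F1 with F4 (KOH, EtOH, rt) gives (E)-3-[2,2-dimethyl-8-(3-methylbut-2-enyl)-2H-chromen-6-yl]-1-[2-hydroxy-4-(methoxymethoxy)phenyl]prop-2-en-1-one F5, and oxidative cyclisation of this 2'-hydroxychalcone (I2 cat., DMSO, 120 °C) gives flavone 16.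

Step 8. Hydride transfer to the β-aryl, β-alkoxy enone may be slow, the facial selectivity may be poor, or the copper enolate may open ring C by β-elimination of the phenoxide and so erode the configuration at C2. The fallback replaces asymmetric catalysis by racemic reduction and kinetic resolution; it sets out from 16 and comes back at 18. Flavone 16 is reduced with an achiral, more active catalyst (Cu(OAc)2, 1,2-bis(diphenylphosphino)benzene, polymethylhydrosiloxane, t-BuOH, toluene, rt; the alcohol protonates the copper enolate directly) to racemic 2-[2,2-dimethyl-8-(3-methylbut-2-enyl)-2H-chromen-6-yl]-7-(methoxymethoxy)-2,3-dihydro-4H-chromen-4-one F6. Kinetic resolution by asymmetric transfer hydrogenation (RhCl(Cp*)(TsDPEN), the ligand enantiomer that reduces the (2R)-ketone, HCO2H/Et3N, EtOAc, rt) converts the (2R)-enantiomer into (2R,4R)-2-[2,2-dimethyl-8-(3-methylbut-2-enyl)-2H-chromen-6-yl]-7-(methoxymethoxy)chroman-4-ol F7. The unreacted (2S)-ketone 18 is separated by chromatography, at the cost of at most half of the material.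

Step 4. The enol oxygen of diketone 11 may add 6-endo to the alkyne and form a 4-pyranone in place of closure onto the C3 carbonyl. The enolate may also add in conjugate fashion to the ynoate, or the silyl group may be lost under the acid. The fallback closes ring C before the alkyne exists; it sets out from 9 and comes back at 14. Compound 9 is condensed with diethyl oxalate (NaOEt, EtOH; then HCl, EtOH, reflux) to ethyl 7-hydroxy-4-oxo-4H-chromene-2-carboxylate F8, which is protected (MOMCl, K2CO3, acetone) as ethyl 7-(methoxymethoxy)-4-oxo-4H-chromene-2-carboxylate F9. Reduction of the activated ester (NaBH4, EtOH/THF, 0 °C) gives 2-(hydroxymethyl)-7-(methoxymethoxy)-4H-chromen-4-one F10, and oxidation (MnO2, CH2Cl2, rt) gives 7-(methoxymethoxy)-4-oxo-4H-chromene-2-carbaldehyde F11. Seyferth–Gilbert homologation with dimethyl (1-diazo-2-oxopropyl)phosphonate (K2CO3, MeOH, 0 °C, short reaction time) converts the aldehyde into alkyne 14.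

**Further compounds**
F1 | step 7 | 1-[2-hydroxy-4-(methoxymethoxy)phenyl]ethanone | CC(=O)c1ccc(OCOC)cc1O
F2 | step 7 | 3-bromo-4-[(2-methylbut-3-yn-2-yl)oxy]benzaldehyde | C#CC(C)(C)Oc1ccc(C=O)cc1Br
F3 | step 7 | 8-bromo-2,2-dimethyl-2H-chromene-6-carbaldehyde | CC1(C)C=Cc2cc(C=O)cc(Br)c2O1
F4 | step 7 | 2,2-dimethyl-8-(3-methylbut-2-enyl)-2H-chromene-6-carbaldehyde | CC(C)=CCc1cc(C=O)cc2c1OC(C)(C)C=C2
F5 | step 7 | (E)-3-[2,2-dimethyl-8-(3-methylbut-2-enyl)-2H-chromen-6-yl]-1-[2-hydroxy-4-(methoxymethoxy)phenyl]prop-2-en-1-one | COCOc1ccc(C(=O)/C=C/c2cc(CC=C(C)C)c3OC(C)(C)C=Cc3c2)c(O)c1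
F6 | step 8 | racemic 2-[2,2-dimethyl-8-(3-methylbut-2-enyl)-2H-chromen-6-yl]-7-(methoxymethoxy)-2,3-dihydro-4H-chromen-4-one | CC(C)=CCc1cc(C2CC(=O)c3ccc(OCOC)cc3O2)cc2c1OC(C)(C)C=C2
F7 | step 8 | (2R,4R)-2-[2,2-dimethyl-8-(3-methylbut-2-enyl)-2H-chromen-6-yl]-7-(methoxymethoxy)chroman-4-ol | CC(C)=CCc1cc([C@H]2C[C@@H](O)c3ccc(OCOC)cc3O2)cc2c1OC(C)(C)C=C2
F8 | step 4 | ethyl 7-hydroxy-4-oxo-4H-chromene-2-carboxylate | CCOC(=O)C1=CC(=O)c2ccc(O)cc2O1
F9 | step 4 | ethyl 7-(methoxymethoxy)-4-oxo-4H-chromene-2-carboxylate | CCOC(=O)C1=CC(=O)c2ccc(OCOC)cc2O1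
F10 | step 4 | 2-(hydroxymethyl)-7-(methoxymethoxy)-4H-chromen-4-one | OCC1=CC(=O)c2ccc(OCOC)cc2O1
F11 | step 4 | 7-(methoxymethoxy)-4-oxo-4H-chromene-2-carbaldehyde | O=CC1=CC(=O)c2ccc(OCOC)cc2O1
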